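**Retrosynthetic overview**

- The strategy rests on ring A, a hexasubstituted benzene whose carbon and oxygen substituents alternate (C1 butanoyl, C2 OH, C3 CH2 bridge, C4 OH, C5 CH3, C6 OCH3). Its only methyl ether sits on C6 between the butanoyl and methyl carbons, where a chelated, hindered OH cannot be methylated selectively, so the OCH3 is brought in on a ring-forming partner.
- Last disconnection: the CH2 bridge between C3 of ring A and ring B. The CH2 is the formyl carbon of a ring A aldehyde, joined to acetylfilicinic acid by organocatalytic reductive alkylation.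
- Ring B is not constructed: commercial 2,4,6-trihydroxyacetophenone is dearomatised by geminal C-dimethylation.
- Key disconnection: ring A bonds C5–C6 and C1–C2, by (4+2) cycloaddition and aromatisation. 1-Methoxy-1,3-bis(trimethylsilyloxy)penta-1,3-diene supplies C2–C5 with both future OH groups and the methyl; 1-methoxyhex-1-yn-3-one supplies C6 with OCH3 and C1 with butanoyl.
- Ring order: ring A is the only ring formed (step 5); it is then formylated at C3 and coupled to ring B.

Key step: step 5

Remark: E/Z isomers of the silyl enol ethers and keto/enol tautomers of the ring B triketone are treated as equivalent; ring B is drawn in the tautomeric form of the target.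

**Route**

Step 1
Reactants: 1 methyl 3-oxopentanoate
Product: 2 methyl 3-(trimethylsilyloxy)pent-2-enoate (E/Z mixture, either isomer serves)
Conditions: Me3SiCl, Et3N, toluene, 20 °C
Reagents that add atoms: chlorotrimethylsilane, C[Si](C)(C)Cl
Why: Silyl enol ether formation by soft enolisation; the enolised β-keto ester should be trapped on oxygen by Me3SiCl with Et3N as base.

Step 2
Reactants: 2 methyl 3-(trimethylsilyloxy)pent-2-enoate
Product: 4 (1Z,3Z)-1-methoxy-1,3-bis(trimethylsilyloxy)penta-1,3-diene, via lithium dienolate 3 (not isolated)
Conditions: LiN(iPr)2, THF, −78 °C; then Me3SiCl, −78 → 20 °C; non-aqueous work-up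
Reagents that add atoms: chlorotrimethylsilane, C[Si](C)(C)Cl
Why: Kinetic γ-deprotonation of the silyloxy enoate gives the extended dienolate, which is O-silylated to the 1,3-bis(silyl enol ether), the standard preparation of such ketene acetal dienes; the diene geometry is irrelevant after aromatisation.

Step 3
Reactants: 5 2-chloro-1,1-dimethoxyethane; 6 butanal
Product: 8 1-methoxyhex-1-yn-3-ol (racemic), via lithium methoxyacetylide 7 (not isolated)
Conditions: LiNEt2 (3 equiv, from n-BuLi and Et2NH), THF, 0 °C; then 6, −78 → 0 °C; pH 7 buffer
Reagents that add atoms: none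
Why: Twofold base-induced elimination of the chloroacetal (loss of methanol and HCl) and deprotonation generate the lithium alkoxyacetylide, which undergoes 1,2-acetylide addition to the aldehyde; the new carbinol centre is racemic and is removed in step 4.

Step 4
Reactants: 8 1-methoxyhex-1-yn-3-ol
Product: 9 1-methoxyhex-1-yn-3-one
Conditions: MnO2 (activated, excess), CH2Cl2, 20 °C
Reagents that add atoms: none
Why: MnO2 oxidation of a propargylic alcohol under neutral, anhydrous conditions should avoid acid-triggered Meyer–Schuster rearrangement of the alkoxyalkynyl carbinol and hydration of the ynol ether.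

Step 5
Reactants: 4 (1Z,3Z)-1-methoxy-1,3-bis(trimethylsilyloxy)penta-1,3-diene (1.5 equiv); 9 1-methoxyhex-1-yn-3-one
Product: 12 1-(4,6-dihydroxy-2-methoxy-3-methylphenyl)butan-1-one, via cyclohexa-1,4-diene cycloadduct 10 (not isolated), via bis(trimethylsilyl) ether 11 (not isolated)
Conditions: toluene, 20 → 80 °C, sealed under argon; then 1 M HCl, THF, 20 °C
Reagents that add atoms: none
Why: The electron-rich ketene acetal diene 4 and ynone 9 should combine in a normal-electron-demand, strongly asynchronous (4+2) cycloaddition in which the bond from diene C4 to the ynone β carbon (future C5–C6 of ring A) leads and the bond from diene C1 to the α carbon (future C1–C2) follows; in the zwitterionic limit this is a vinylogous Mukaiyama–Michael addition followed by 6-exo-trig collapse of the allenolate carbon onto the C1 oxocarbenium (ester) carbon. The closest known reaction type is the Diels–Alder/aromatisation of 1-alkoxy-1,3-bis(silyloxy)buta-1,3-dienes with alkynyl ketones and esters, which gives resorcinols after loss of the acetal alkoxy group. Ring A is closed by the cycloaddition itself, and cycloadduct 10 should aromatise by 1,4-elimination of methanol from the acetal carbon and the CH(CH3) hydrogen to give 11, whose silyl ethers are cleaved by dilute acid. No stereocentre survives, since the two sp3 ring carbons of 10 and the diene geometry are erased on aromatisation. The step needs regiocontrol and chemoselectivity: the largest HOMO coefficient of 4 lies at the CH(CH3) terminus and the β carbon is the electrophilic site of the push-pull ynone (as in a β-alkoxy enone), so OCH3 should end up between butanoyl and methyl, while thermal conditions without Lewis acid disfavour attack of diene C2 on the ketone (the (3+3) salicylate mode). The methyl ynol ether has no β-hydrogen and so cannot fragment to a ketene on heating.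

Step 6
Reactants: 12 1-(4,6-dihydroxy-2-methoxy-3-methylphenyl)butan-1-one
Product: 14 3-butanoyl-2,6-dihydroxy-4-methoxy-5-methylbenzaldehyde, via aryl chloro(methoxy)methane 13 (not isolated)
Conditions: Cl2CHOMe, TiCl4, CH2Cl2, −78 → 0 °C; then ice, 1 M HCl
Reagents that add atoms: dichloromethyl methyl ether, COC(Cl)Cl; water, O
Why: Rieche formylation (electrophilic aromatic substitution) can only occur at the single unsubstituted ring carbon, which is activated by two flanking titanium phenoxides; the ketone is already chelated to its ortho OH, so the neighbouring OCH3 should not be cleaved at low temperature.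

Step 7
Reactants: 15 2,4,6-trihydroxyacetophenone
Product: 17 2-acetyl-3,5-dihydroxy-6,6-dimethylcyclohexa-2,4-dien-1-one (acetylfilicinic acid), via C-monomethyl ketone 16 (not isolated)
Conditions: MeI (2.2 equiv), NaOMe (3 equiv), MeOH, 0 → 20 °C; then aq. HCl
Reagents that add atoms: iodomethane, CI
Why: Dearomatising C-alkylation of the ambident phloroglucinol phenoxide, the classical preparation of acylfilicinic acids; the second methyl should enter at the already methylated, most electron-rich ring carbon, and stoichiometry limits further methylation.

Step 8
Reactants: 14 3-butanoyl-2,6-dihydroxy-4-methoxy-5-methylbenzaldehyde; 17 acetylfilicinic acid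
Product: 19 Aspidin AB, 2-acetyl-4-[(3-butanoyl-2,6-dihydroxy-4-methoxy-5-methylphenyl)methyl]-3,5-dihydroxy-6,6-dimethylcyclohexa-2,4-dien-1-one, via Knoevenagel alkylidene 18 (not isolated)
Conditions: diethyl 2,6-dimethyl-1,4-dihydropyridine-3,5-dicarboxylate (Hantzsch ester, 1.2 equiv), L-proline (20 mol %), CH2Cl2, 20 °C
Reagents that add atoms: none
Why: Three-component organocatalytic reductive alkylation; proline-mediated Knoevenagel condensation at the free enolic ring carbon (C4) of 17 gives alkylidene 18, and conjugate hydride transfer from the Hantzsch ester should reduce it to the CH2 bridge without touching the aryl ketone, the acetyl group or the phenols; no stereocentre is formed.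

**Compound list**

1 | methyl 3-oxopentanoate | CCC(=O)CC(=O)OC | starting material
2 | methyl 3-(trimethylsilyloxy)pent-2-enoate (E/Z mixture) | CCC(O[Si](C)(C)C)=CC(=O)OC | intermediate
3 | lithium dienolate of 2 | [Li+].CC=C(O[Si](C)(C)C)C=C([O-])OC | intermediate (not isolated)
4 | (1Z,3Z)-1-methoxy-1,3-bis(trimethylsilyloxy)penta-1,3-diene | C/C=C(O[Si](C)(C)C)/C=C(/OC)O[Si](C)(C)C | intermediate
5 | 2-chloro-1,1-dimethoxyethane | COC(CCl)OC | starting material
6 | butanal | CCCC=O | starting material
7 | lithium methoxyacetylide | [Li]C#COC | intermediate (not isolated)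
8 | 1-methoxyhex-1-yn-3-ol (racemic) | CCCC(O)C#COC | intermediate
9 | 1-methoxyhex-1-yn-3-one | CCCC(=O)C#COC | intermediate
10 | 1-[2,6-dimethoxy-3-methyl-4,6-bis(trimethylsilyloxy)cyclohexa-1,4-dien-1-yl]butan-1-one (configuration at the two sp3 ring carbons not defined) | CCCC(=O)C1=C(OC)C(C)C(O[Si](C)(C)C)=CC1(OC)O[Si](C)(C)C | intermediate (not isolated)
11 | 1-[2-methoxy-3-methyl-4,6-bis(trimethylsilyloxy)phenyl]butan-1-one | CCCC(=O)c1c(O[Si](C)(C)C)cc(O[Si](C)(C)C)c(C)c1OC | intermediate (not isolated)
12 | 1-(4,6-dihydroxy-2-methoxy-3-methylphenyl)butan-1-one | CCCC(=O)c1c(O)cc(O)c(C)c1OC | intermediate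
13 | 1-{3-[chloro(methoxy)methyl]-2,4-dihydroxy-6-methoxy-5-methylphenyl}butan-1-one (racemic) | CCCC(=O)c1c(O)c(C(Cl)OC)c(O)c(C)c1OC | intermediate (not isolated)
14 | 3-butanoyl-2,6-dihydroxy-4-methoxy-5-methylbenzaldehyde | CCCC(=O)c1c(O)c(C=O)c(O)c(C)c1OC | intermediate
15 | 2,4,6-trihydroxyacetophenone | CC(=O)c1c(O)cc(O)cc1O | starting material
16 | 1-(2,4,6-trihydroxy-3-methylphenyl)ethan-1-one | CC(=O)c1c(O)cc(O)c(C)c1O | intermediate (not isolated)
17 | 2-acetyl-3,5-dihydroxy-6,6-dimethylcyclohexa-2,4-dien-1-one (acetylfilicinic acid) | CC(=O)C1=C(O)C=C(O)C(C)(C)C1=O | intermediate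
18 | 2-acetyl-4-[(3-butanoyl-2,6-dihydroxy-4-methoxy-5-methylphenyl)methylidene]-3-hydroxy-6,6-dimethylcyclohex-2-ene-1,5-dione (alkene geometry not defined) | CCCC(=O)c1c(O)c(C=C2C(=O)C(C)(C)C(=O)C(C(C)=O)=C2O)c(O)c(C)c1OC | intermediate (not isolated)
19 | Aspidin AB | CCCC(=O)c1c(O)c(CC2=C(O)C(C)(C)C(=O)C(C(C)=O)=C2O)c(O)c(C)c1OC | target

**Step count**

Total: 8 steps. Longest linear sequence: 5 steps (steps 1, 2, 5, 6, 8).

**Steps most likely to fail**

1. Step 5. Donation from the methoxy group raises the LUMO of the ynone, so the cycloaddition may be slow enough for the diene to desilylate or decompose first. The first C–C bond may also form without ring closure (silyl transfer to an open-chain Michael adduct), or closure may follow the aldol-type (3+3) course to a salicylate.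
 Fallback: this abandons cycloaromatisation and uses the fact that in aldehyde 14 the OCH3 lies para to the formyl group and between two ring positions that are equivalent before substitution. It does not branch from a numbered intermediate (steps 1 to 6 are bypassed): it sets out from purchased 2,4,6-trihydroxytoluene F1 and comes back to the route at aldehyde 14. Vilsmeier–Haack formylation (POCl3, DMF, then water) should give 2,4,6-trihydroxy-3-methylbenzaldehyde F2. Mono-O-methylation (Me2SO4, 1 equiv, K2CO3, acetone) should take the OH para to the formyl group, the only one not hydrogen-bonded to it and the most acidic, giving 2,6-dihydroxy-4-methoxy-3-methylbenzaldehyde F3. Friedel–Crafts C-butanoylation at the single free ring carbon (butanoyl chloride, TiCl4, CH2Cl2, or by way of the O-butanoate and Fries rearrangement) then gives 14.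

2. Step 8. Knoevenagel condensation of the hindered, doubly hydrogen-bonded aldehyde may be slow. Alkylidene 18 may also be intercepted by a second molecule of 17 or by the ortho phenol (cyclisation towards a xanthene-type product) before hydride transfer.
 Fallback: this sets out from phenol 12, bypasses 14 and comes back at target 19. Mannich aminomethylation of 12 at its only free ring carbon (dimethylmethyleneiminium iodide, CH2Cl2/MeCN, 20 °C) should give 1-{3-[(dimethylamino)methyl]-2,4-dihydroxy-6-methoxy-5-methylphenyl}butan-1-one F4. Heating F4 with 17 (dioxane, 90 °C) should expel dimethylamine to form the ortho-quinone methide, which is trapped by Michael addition of the enolic carbon of 17 to give 19.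

3. Step 7. C-methylation may be unselective: it may stop at 16, place the second methyl on the other free ring carbon, run on to tri- and tetramethyl triones, or methylate oxygen.
 Fallback: this sets out from 15 and comes back at 17, using a second acetyl group to block one ring carbon. C-acetylation of 15 (Ac2O, BF3·OEt2, 60 °C) should give 2,4-diacetylphloroglucinol F5, in which only one ring carbon is free. MeI/NaOMe in MeOH can then only dimethylate that carbon, giving 2,4-diacetyl-3,5-dihydroxy-6,6-dimethylcyclohexa-2,4-dien-1-one F6, whose two acetyl groups are equivalent by tautomerism. Retro-Claisen removal of one acetyl group (aq. H2SO4, 80 °C, stopped at the mono-acyl stage) gives 17.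

**Further compounds**

F1 | step 5 | 2,4,6-trihydroxytoluene (purchased) | Cc1c(O)cc(O)cc1O
F2 | step 5 | 2,4,6-trihydroxy-3-methylbenzaldehyde | O=Cc1c(O)cc(O)c(C)c1O
F3 | step 5 | 2,6-dihydroxy-4-methoxy-3-methylbenzaldehyde | O=Cc1c(O)cc(OC)c(C)c1O
F4 | step 8 | 1-{3-[(dimethylamino)methyl]-2,4-dihydroxy-6-methoxy-5-methylphenyl}butan-1-one | CCCC(=O)c1c(O)c(CN(C)C)c(O)c(C)c1OC
F5 | step 7 | 2,4-diacetylphloroglucinol, 1,1'-(2,4,6-trihydroxy-1,3-phenylene)di(ethan-1-one) | CC(=O)c1c(O)cc(O)c(C(C)=O)c1O
F6 | step 7 | 2,4-diacetyl-3,5-dihydroxy-6,6-dimethylcyclohexa-2,4-dien-1-one | CC(=O)C1=C(O)C(C(C)=O)=C(O)C(C)(C)C1=O
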